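The readings were generated by integration on assumed constants; the scatter is artificial.

A small charge of precatalyst, 6.9 mM, goes into this flask with a racemic substrate pair and a solid reagent, none of which is yet in solution.

all flasks: left-handed substrate 0.46 M; right-handed substrate 0.46 M

| charge | solid reagent | precatalyst | remark |
|---|---|---|---|
| north | 0.92 M | 3.5 mM | run made earlier |
| south-east | 0.92 M | 14 mM | run made earlier |
| flask | 0.920 M | 6.9 mM |  |

- north (time / h: left-handed product / %, left-handed substrate / %): 1.33: 0, 49.9; 4.00: 2.7, 48.5; 8.00: 6.9, 42.7; 10.0: 10.1, 39.8; 15.0: 19.3, 31.2; 20.0: 28.2, 22.1; 25.0: 35.6, 15.3
- south-east (time / h: left-handed product / %, left-handed substrate / %): 4.00: 6.9, 43.9; 8.00: 21.8, 27.9; 10.0: 29.2, 21.1; 15.0: 42.4, 8.3; 20.0: 47.7, 2.6; 25.0: 49.0, 1.0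

(standard deviation of a reading: 0.3 percentage points)

* factor on the rate of making left-handed product when 20% of the left-handed substrate and right-handed substrate together are converted if precatalyst is charged twice over
* factor on the rate when 20% of the left-handed substrate and right-handed substrate together are converted if precatalyst is charged at 60 mM instead

- catalyst is single-handed; left-handed substrate and right-handed substrate are mirror images of each other, charged as a racemate, each of them at the stated concentration
- as a solid, counted per litre of solution: solid reagent
- candidate steps: partner + catalyst + left-handed substrate -> catalyst + left-handed product; partner + catalyst + right-handed substrate -> catalyst + right-handed product; solid reagent <-> partner; precatalyst -> catalyst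
- at the start none of the solid reagent is in solution

I compare the two earlier runs at equal left-handed product. The north run reaches 6.9% at 8.00 h, and the south-east run reaches 6.9% at 4.00 h. The south-east run holds 4.00 times the north charge, yet it needs half the time. The logarithm of that time ratio over the logarithm of the charge ratio is the charge order, an apparent order, and these two readings give 0.500. If the curves keep one shape, the rate at equal conversion goes as one over that time, so for this flask I expect 1.41 for the doubled charge and 2.95 for 60 mM.

The forecast gives 1.4 and 2.6. It uses the same square root but goes below my second figure, since it reads a shortfall that “hints that partner supply limits the rate”.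

The flask gives 1.44 and 3.03.

    partner + catalyst + left-handed substrate → catalyst + left-handed product (k = 110 M⁻² h⁻¹)
    partner + catalyst + right-handed substrate → catalyst + right-handed product (k = 25.0 M⁻² h⁻¹)
    solid reagent ⇌ partner, rate k3*(cs3 - [partner]) while solid is left; crystals form when [partner] > cs3 (solubility = 0.410 M, k = 1.60 h⁻¹)
    precatalyst → catalyst (k = 0.0330 h⁻¹)

At 12.5 h this flask holds 33.8% of its charge as catalyst and 66.2% still as precatalyst, with 0.033 h⁻¹ as the rate constant of that conversion. This flask then holds 24.4% left-handed product. The charge order of 0.500 puts that level at 17.6 h in the north run, whose readings are 19.3% at 15.0 h and 28.2% at 20.0 h.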